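**Retrosynthetic overview**

1. The target is traced back to its aryl triisopropylsilyl ether; the silyl group is removed by fluoride in the flask of the key step.
2. Key cut: C2–C3, the ketone α-carbon to the quaternary carbon. The α-carbon comes as an electrophilic copper α-oxo-carbenoid made from an aryl diazomethyl ketone (an enolonium equivalent). C3 comes as the γ-carbon of (2E,6E)-farnesylboronic acid. Both carbons are natural nucleophiles. Allyl transposition creates the vinyl group, and a chiral bisoxazoline on copper is meant to set C3 in the same event.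
3. The diazoketone comes from 1-(2-hydroxy-6-methylphenyl)ethanone by O-silylation and detrifluoroacetylative diazo transfer. The boronic acid comes from (2E,6E)-farnesol by one palladium-catalysed borylation.
4. No ring is formed: the benzene ring is bought intact, so there is no ring-forming order.

Assumption: the ligand enantiomer is chosen to give the 3R product; the sense of induction is checked on the first run; farnesol is used as the ≥98% (2E,6E) isomer.

**Route**

Step 1
Reactants: 1 1-(2-hydroxy-6-methylphenyl)ethan-1-one
Product: 2 1-[2-methyl-6-(triisopropylsilyloxy)phenyl]ethan-1-one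
Conditions: TIPSCl, imidazole, DMAP (cat.), DMF, 40 °C
Reagents that add atoms: chlorotri(propan-2-yl)silane (TIPSCl), CC(C)[Si](Cl)(C(C)C)C(C)C
Why: Silyl ether protection of the phenol; a free ortho-OH would trap the later copper carbenoid by intramolecular O–H insertion to a benzofuranone, and the bulky, weakly basic silyloxy oxygen neither migrates to the enolate in step 2 nor readily forms an oxonium ylide in step 4.

Step 2
Reactants: 2 1-[2-methyl-6-(triisopropylsilyloxy)phenyl]ethan-1-one
Product: 5 2-diazo-1-[2-methyl-6-(triisopropylsilyloxy)phenyl]ethan-1-one, via lithium enolate 3 (not isolated), via trifluoroacetyl ketone 4 (not isolated)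
Conditions: LiN(SiMe3)2, THF, –78 °C; CF3CO2CH2CF3, –78 °C; aqueous wash, crude carried on; 4-acetamidobenzenesulfonyl azide, Et3N, H2O (1 equiv), MeCN, 20 °C
Reagents that add atoms: lithium bis(trimethylsilyl)amide, [Li+].C[Si](C)(C)[N-][Si](C)(C)C (the lithium of 3 only); 2,2,2-trifluoroethyl trifluoroacetate, O=C(OCC(F)(F)F)C(F)(F)F (the trifluoroacetyl group, present only in 4); 4-acetamidobenzenesulfonyl azide, CC(=O)Nc1ccc(cc1)S(=O)(=O)N=[N+]=[N-] (the two diazo nitrogens of 5)
Why: Danheiser detrifluoroacetylative diazo transfer (a deacylative Regitz transfer): the kinetic enolate is C-acylated by the trifluoroethyl ester, and the activated 1,3-diketone takes N2 from the sulfonyl azide while the trifluoroacetyl group leaves on the sulfonamide nitrogen.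

Step 3
Reactants: 6 (2E,6E)-3,7,11-trimethyldodeca-2,6,10-trien-1-ol [(2E,6E)-farnesol]
Product: 7 [(2E,6E)-3,7,11-trimethyldodeca-2,6,10-trien-1-yl]boronic acid
Conditions: B2(OH)4, [Pd(MeCN)4](BF4)2 (1 mol %), DMSO–MeOH, 20 °C, Ar; extracted under Ar, used as a titrated toluene solution
Reagents that add atoms: tetrahydroxydiboron, OB(O)B(O)O
Why: Palladium-catalysed direct borylation of an allylic alcohol with tetrahydroxydiboron (allylpalladium formation, then B–B transmetallation), which gives the linear primary allylboronic acid with both E alkenes unchanged; no stereocentre is formed.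

Step 4
Reactants: 5 2-diazo-1-[2-methyl-6-(triisopropylsilyloxy)phenyl]ethan-1-one; 7 [(2E,6E)-3,7,11-trimethyldodeca-2,6,10-trien-1-yl]boronic acid
Product: 9 (3R,6E)-3-ethenyl-1-(2-hydroxy-6-methylphenyl)-3,7,11-trimethyldodeca-6,10-dien-1-one, via silyl ether 8 (not isolated)
Conditions: Cu(O2CC4H3S) (copper thiophene-2-carboxylate, 10 mol %), t-Bu-BOX (12 mol %, whichever enantiomer leads to the 3R product), toluene, –20 °C, 5 added over 2 h to 7 (1.3 equiv); then Bu4NF (5 equiv), THF, 0 °C
Reagents that add atoms: none
Why: Proposed new method: the copper-catalysed carbene cross-coupling of an α-diazoketone with a γ,γ-disubstituted allylboronic acid is known in racemic form to give this branched (γ-attack) α-allyl ketone with a quaternary carbon, the diazo carbon acting after N2 loss as an electrophilic α-oxo-carbenoid toward the nucleophilic allyl group; what is new is the chiral bisoxazoline, 2,2'-(propane-2,2-diyl)bis(4-tert-butyl-4,5-dihydro-1,3-oxazole), which sits on copper while the carbenoid carbon bonds to C3 of the farnesyl unit (methyl and chain positions fixed by the 2E geometry) in a compact γ-transfer transition state and should therefore choose one face of C3 to give the 3R centre, the closest known asymmetric reactions being bisoxazoline–copper cyclopropanation of trisubstituted alkenes and copper-catalysed [2,3]-rearrangements of allyl ylides; protonolysis of the copper enolate by B–OH releases 8, and fluoride then cleaves the aryl silyl ether without touching the alkenes or the non-epimerisable quaternary centre.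

**Compound list**

1 | 1-(2-hydroxy-6-methylphenyl)ethan-1-one | CC(=O)c1c(C)cccc1O | starting material
2 | 1-[2-methyl-6-(triisopropylsilyloxy)phenyl]ethan-1-one | CC(=O)c1c(C)cccc1O[Si](C(C)C)(C(C)C)C(C)C | intermediate
3 | lithium 1-[2-methyl-6-(triisopropylsilyloxy)phenyl]ethen-1-olate | [Li+].[O-]C(=C)c1c(C)cccc1O[Si](C(C)C)(C(C)C)C(C)C | intermediate
4 | 4,4,4-trifluoro-1-[2-methyl-6-(triisopropylsilyloxy)phenyl]butane-1,3-dione | O=C(CC(=O)C(F)(F)F)c1c(C)cccc1O[Si](C(C)C)(C(C)C)C(C)C | intermediate
5 | 2-diazo-1-[2-methyl-6-(triisopropylsilyloxy)phenyl]ethan-1-one | [N-]=[N+]=CC(=O)c1c(C)cccc1O[Si](C(C)C)(C(C)C)C(C)C | intermediate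
6 | (2E,6E)-3,7,11-trimethyldodeca-2,6,10-trien-1-ol [(2E,6E)-farnesol] | CC(C)=CCC/C(C)=C/CC/C(C)=C/CO | starting material
7 | [(2E,6E)-3,7,11-trimethyldodeca-2,6,10-trien-1-yl]boronic acid | CC(C)=CCC/C(C)=C/CC/C(C)=C/CB(O)O | intermediate
8 | (3R,6E)-3-ethenyl-3,7,11-trimethyl-1-[2-methyl-6-(triisopropylsilyloxy)phenyl]dodeca-6,10-dien-1-one | C=C[C@](C)(CC/C=C(\C)CCC=C(C)C)CC(=O)c1c(C)cccc1O[Si](C(C)C)(C(C)C)C(C)C | intermediate
9 | (3R,6E)-3-ethenyl-1-(2-hydroxy-6-methylphenyl)-3,7,11-trimethyldodeca-6,10-dien-1-one | C=C[C@](C)(CC/C=C(\C)CCC=C(C)C)CC(=O)c1c(C)cccc1O | target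

**Count and risks**

Total step count: 4. Longest linear sequence: 3 (1 → 2 → 5 → 9); 7 is made in one step from 6.

Most likely to fail, first: step 4. The racemic coupling has precedent, but the enantioselectivity is untested. The carbenoid may also attack the trisubstituted alkenes or the silyloxy oxygen, and any 2Z isomer in 7 gives the enantiomer. The fallback replaces the carbene coupling by a closed-transition-state allylboration; it sets out from 5 (with 7) and comes back at 8.
- Diazoketone 5 is oxidised with dimethyldioxirane (acetone, 0 °C) to 2-[2-methyl-6-(triisopropylsilyloxy)phenyl]-2-oxoacetaldehyde F1, in which the future α-carbon is again the electrophile.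
- Acid 7 is esterified with pinacol (MgSO4, Et2O) to the (2E,6E)-farnesylboronic acid pinacol ester F2.
- F1 and F2 are joined with a chiral BINOL-derived phosphoric acid [(S)-TRIP as the working choice, 5 mol %, toluene, 4 Å sieves, –40 °C]. The chair Zimmerman–Traxler transition state gives the (2S,3S)-α-hydroxy ketone F3: the 2E geometry places OH syn to the methyl group, and the acid chooses the aldehyde face (antipode if the sense is opposite).
- SmI2 (THF–MeOH, –78 °C) removes the α-hydroxyl of F3 to give 8, which is desilylated as in step 4.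

Second: step 3. Acid 7 is oxygen-sensitive and cannot be chromatographed; partial oxidation or E/Z erosion would go straight into the key step. The fallback isolates the boron nucleophile as a crystalline salt; it sets out from 6 and comes back at 7. The crude product of the same borylation is treated with aqueous KHF2 (MeOH, 0 °C) to give potassium (2E,6E)-farnesyltrifluoroborate F4. This is recrystallised (acetone–Et2O) to upgrade isomeric purity and can be stored. Me3SiCl and H2O (MeCN, 20 °C) release 7 just before use.

Third: step 2. C-acylation of the hindered 2,6-disubstituted aryl ketone enolate may be slow, and the silyl group may shift or be lost in the basic transfer medium. The fallback avoids enolate acylation; it sets out from 2 and comes back at 5. Bromination with PhNMe3Br3 (THF, 0–20 °C) gives 2-bromo-1-[2-methyl-6-(triisopropylsilyloxy)phenyl]ethan-1-one F5. N,N'-ditosylhydrazine and DBU (THF, 0 °C) then turn the bromide into the diazo group by N-alkylation and loss of two sulfinates, giving 5.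

**Further compounds**

F1 | step 4 | 2-[2-methyl-6-(triisopropylsilyloxy)phenyl]-2-oxoacetaldehyde | O=CC(=O)c1c(C)cccc1O[Si](C(C)C)(C(C)C)C(C)C
F2 | step 4 | 4,4,5,5-tetramethyl-2-[(2E,6E)-3,7,11-trimethyldodeca-2,6,10-trien-1-yl]-1,3,2-dioxaborolane | CC(C)=CCC/C(C)=C/CC/C(C)=C/CB1OC(C)(C)C(C)(C)O1
F3 | step 4 | (2S,3S,6E)-3-ethenyl-2-hydroxy-3,7,11-trimethyl-1-[2-methyl-6-(triisopropylsilyloxy)phenyl]dodeca-6,10-dien-1-one | C=C[C@](C)(CC/C=C(\C)CCC=C(C)C)[C@H](O)C(=O)c1c(C)cccc1O[Si](C(C)C)(C(C)C)C(C)C
F4 | step 3 | potassium trifluoro[(2E,6E)-3,7,11-trimethyldodeca-2,6,10-trien-1-yl]borate | [K+].CC(C)=CCC/C(C)=C/CC/C(C)=C/C[B-](F)(F)F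
F5 | step 2 | 2-bromo-1-[2-methyl-6-(triisopropylsilyloxy)phenyl]ethan-1-one | BrCC(=O)c1c(C)cccc1O[Si](C(C)C)(C(C)C)C(C)C
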